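## Analysis of the target

The target is an acyclic 8-O-4' neolignan. Ring A, a 3,4,5-trimethoxyphenyl group, sits on C7 of a three-carbon chain C7–C8–C9 (C9 is a methyl group). C8 is bound through an ether oxygen to C4' of ring B, a benzene ring with a methoxy group at C3' and a 3-hydroxypropyl chain at C1'. No ring has to be made; the problem is two carbon–oxygen bonds on neighbouring sp3 carbons.

C7 (S) is a secondary benzylic alcohol and C8 (R) a secondary alkyl aryl ether. They are adjacent and erythro: in a Fischer projection with ring A and C9 on the vertical axis, the C7 hydroxyl and the C8 aryloxy group lie on the same side.

The benzylic alcohol on an electron-rich ring ionises easily in acid (epimerisation at C7, loss of water). Both rings are oxidisable. The primary alcohol on the ring B side chain competes in any acylation or oxidation aimed at the C7 hydroxyl.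

The difficulty lies in the C8–O4' bond, which joins a secondary carbon next to a carbinol to a phenol oxygen, and in fixing two contiguous acyclic stereocentres in the absolute sense without a ring to relay stereochemistry.

The strategy rests on the oxygen pattern O4 (para on ring A)–C7(OH)–C8–O4'. This is what remains when a 4-propenylphenol radical is captured at C8 by a phenoxyl oxygen and the ring A quinone methide is then hydrated at C7. Only the methyl group on O4 is not delivered by that event. The methoxy groups at C3 and C5 of ring A are the substituents that keep the ring carbons of that radical out of the coupling.

## Retrosynthetic reasoning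

**6 back to 5.** No bond is cut; target 6 is taken from its racemate 5 by enantiomer separation. The skeleton-forming step joins two achiral radicals with no chiral influence, so the absolute configuration can only be sorted afterwards. Sorting on the final compound means no later step can erode it. The forward operation must part the (1S,2R) from the (1R,2S) form and identify which is which.

**5 back to 4.** The O4–CH3 bond on ring A is cut. The para oxygen of ring A has to be a free phenol during the radical chemistry, since it is the site of oxidation. Of the three hydroxyls of 4 it is the only acidic one, so it can be methylated without protecting the others. Once O4 is capped, C7 can no longer epimerise through a quinone methide. This is therefore the stage at which the erythro racemate 5 is freed from the material of threo configuration that the coupling also delivers.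

**4 back to 3.** The C7–O bond is cut, which is the reverse of a hydration. Quinone methide 3 is electrophilic at C7, and 1,6-addition there restores the aromaticity of ring A. The forward step only needs an aqueous medium. It creates C7 without facial control, so both relative configurations of C7 and C8 are expected in the crude product and 4 is carried forward unseparated.

**3 back to 1 and 2.** The C8–O4' bond is cut homolytically. This is the bond that ionic methods make only with effort, and cutting it turns both halves into catalogue phenols: propenylphenol 1 supplies ring A and C7–C9, and phenol 2 supplies ring B with its side chain complete. The whole skeleton is then assembled in one operation with no protecting group. The forward reaction must oxidise both phenols by one electron, pair the radical of 1 with that of 2 rather than with itself, and join C8 to the oxygen rather than to the free ring carbon C5' of 2.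

## Alternatives that were turned down

**Alternative 1:** The ether is cut on its other side, between the oxygen and C4' of ring B. In the forward key step the potassium alkoxide of the enantiopure alcohol A3 displaces fluoride from the fluoroarene A2 in a nucleophilic aromatic substitution to give aldehyde A1.
- For it: the C8–O bond is never broken, so the configuration brought in with A3 is kept, and the formyl group both activates the ring and serves as the handle for the side chain.
- Against it: A3 must first be made as a single erythro enantiomer with its two secondary hydroxyls told apart. A ring activated by one para-formyl group and carrying an ortho-methoxy group is a sluggish substrate, and the alkoxide can also add to the aldehyde. Afterwards A1 still needs a two-carbon homologation, an olefin reduction, an ester reduction and removal of the acetal protecting group.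
- Comparison: this route is clearly stronger on stereocontrol, since nothing is lost to a diastereomer or a wrong enantiomer. It is roughly three times as long and depends on protecting groups. The chosen route offers the complete skeleton with all oxygens in place in one step, at the price of separations.

**Alternative 2:** The chain is cut at C7–C8. A thiamine-dependent carboligase (benzaldehyde lyase) uses aldehyde A5 as acyl-anion donor and A6 as acceptor to give the (R)-acyloin A4.
- For it: C8 is set catalytically in water from two cheap aldehydes, and on this point it is stronger than the chosen route.
- Against it: the step builds the one bond of the target that is already present in the commercial C6–C3 unit 1, and leaves the hard C8–O4' bond unmade. A4 carries a free hydroxyl at C8, which must be arylated with retention. A displacement at C8 would invert it to the wrong configuration, so only an aryl–oxygen bond-forming method such as that of alternative 1 will do. The acyloin also racemises and isomerises under the base this needs. In practice A4 has to be reduced and its hydroxyls differentiated, which leads to A3 and to the full length of alternative 1.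
- Comparison: excellent for one stereocentre, but it adds steps where the chosen route needs none.

**Alternative 3:** The bond between ring A and C7 is cut. An aryltitanium triisopropoxide species derived from the ring A Grignard reagent adds at low temperature to the lactate-derived (R)-aryloxy aldehyde A8 to give the silyl-protected erythro alcohol A7.
- For it: C8 comes from the chiral pool. With a non-chelating titanium reagent the polar aryloxy group lies anti to the incoming aryl group (Felkin–Anh), which leads to the erythro relationship. The route is convergent and needs no resolution; in material efficiency per stereoisomer it is the strongest of the four.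
- Against it: A8 is an α-aryloxy aldehyde that enolises and racemises readily. The selectivity depends on suppressing chelation completely, and any leakage erodes the erythro selectivity, so a diastereomer separation is needed all the same. The side-chain alcohol has to be protected and freed again, and stoichiometric organometallic reagents are needed at low temperature. About six steps are required.
- Comparison: the chosen route gives up absolute control but reaches the target in three operations from two commercial phenols without protecting groups or air-sensitive reagents.

Key step: step 1

## Route

Remarks on the chemistry:
- Compounds 3, 4 and 5 are racemates; each is drawn as the enantiomer that maps onto 6.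
- Compounds 1 and 2 are taken as catalogue compounds. The E/Z purity of 1 is immaterial, because the olefin geometry is lost in 3.
- The coupling is expected to deliver 4 together with its C7 epimer (the threo diastereomer). This by-product is carried through the methylation and removed there; it is described in words and is not a numbered compound of the route.

**Step 1**
Reactants: 1 (E)-2,6-dimethoxy-4-(prop-1-en-1-yl)phenol; 2 4-(3-hydroxypropyl)-2-methoxyphenol (dihydroconiferyl alcohol)
Product: 4 erythro-1-(4-hydroxy-3,5-dimethoxyphenyl)-2-[4-(3-hydroxypropyl)-2-methoxyphenoxy]propan-1-ol (racemate), via ring A quinone methide 3 (not isolated)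
Conditions: Ag2O (1.5 equiv), 2 (4 equiv), acetone–H2O, rt, dark, N2, 1 added over several hours; filter through Celite; then cat. AcOH, rt
Reagents that add atoms: water, O
Why: Ag2O is a one-electron oxidant (monovalent silver going to zerovalent silver) that turns both phenols into phenoxyl radicals; combination of the oxygen of the radical from 2 with C8 of the radical from 1 forms the C8–O4' bond and leaves ring A as the para-quinone methide 3, and 1,6-addition of water at C7 then restores the aromatic ring and gives the benzylic alcohol. The closest known reaction type is the Ag2O- or peroxidase-mediated dehydrogenative coupling of propenylphenols to 8-O-4' neolignans and of monolignols to β-aryl ethers. No ring is closed. C8 is created in the union of two achiral radicals and is racemic; C7 is created when water adds to either face of the planar quinone methide under no more than weak 1,2-induction from C8, so the erythro racemate 4 is expected together with its threo diastereomer (the C7 epimer), at best with a modest erythro bias from the 3,5-dimethoxy pattern of the quinone methide, and the step is not asked to choose between them. The step needs cross-coupling over homo-coupling and O4'–C8 over C5'–C8 bonding. The first is served by adding 1 slowly to an excess of 2, so that the more easily oxidised propenylphenol radical meets radicals of 2 far more often than its own kind. For the second, the two methoxy groups ortho to the oxygen of 1 and its substituted para position leave C8 as the only carbon of that radical where a lasting bond can form, which fixes the carbon terminus; the oxygen terminus is favoured by the high spin density on the phenoxyl oxygen of 2, but C5' of ring B is free, so a phenylcoumaran from C8–C5' bonding is an expected by-product to be removed by chromatography.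

**Step 2**
Reactants: 4 erythro-1-(4-hydroxy-3,5-dimethoxyphenyl)-2-[4-(3-hydroxypropyl)-2-methoxyphenoxy]propan-1-ol (racemate, used as the crude mixture with its C7 epimer)
Product: 5 erythro-2-[4-(3-hydroxypropyl)-2-methoxyphenoxy]-1-(3,4,5-trimethoxyphenyl)propan-1-ol (racemate)
Conditions: MeI (1.5 equiv), K2CO3 (2 equiv), acetone, rt to 40 °C; then SiO2 chromatography (erythro/threo separation)
Reagents that add atoms: iodomethane, CI
Why: Williamson ether synthesis; K2CO3 deprotonates only the phenol and not the two alcohols, so MeI alkylates O4 of ring A alone and no stereocentre is touched. With the para oxygen capped, C7 can no longer epimerise through a quinone methide, so the erythro racemate 5 can be separated on silica from its threo diastereomer (the methyl ether of the C7 epimer of 4), the two series being told apart by the H7–H8 coupling constant.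

**Step 3**
Reactants: 5 erythro-2-[4-(3-hydroxypropyl)-2-methoxyphenoxy]-1-(3,4,5-trimethoxyphenyl)propan-1-ol (racemate)
Product: 6 (1S,2R)-2-[4-(3-hydroxypropyl)-2-methoxyphenoxy]-1-(3,4,5-trimethoxyphenyl)propan-1-ol
Conditions: preparative HPLC, cellulose tris(3,5-dimethylphenylcarbamate) on silica, n-hexane/i-PrOH, rt
Reagents that add atoms: none
Why: Direct enantiomer separation on a polysaccharide carbamate chiral stationary phase, a standard method for 1-aryl-2-aryloxypropan-1-ols; both stereocentres were set in step 1 and are only sorted here, and neutral normal-phase elution leaves the benzylic alcohol and the aryl ether untouched. The (1S,2R) fraction is to be identified by Mosher ester analysis at C7 on a small sample.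

A lipase-mediated kinetic resolution was considered for this step and set aside. The only unhindered hydroxyl is the remote primary one, which carries no stereochemical information, and the C7 hydroxyl is flanked by two large groups that lipases accept poorly.

## Compound list

1 | (E)-2,6-dimethoxy-4-(prop-1-en-1-yl)phenol | C/C=C/c1cc(OC)c(O)c(OC)c1 | starting material
2 | 4-(3-hydroxypropyl)-2-methoxyphenol (dihydroconiferyl alcohol) | COc1cc(CCCO)ccc1O | starting material
3 | 4-{2-[4-(3-hydroxypropyl)-2-methoxyphenoxy]propylidene}-2,6-dimethoxycyclohexa-2,5-dien-1-one (racemate, R drawn; not isolated) | COC1=CC(=C[C@@H](C)Oc2ccc(CCCO)cc2OC)C=C(OC)C1=O | intermediate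
4 | erythro-1-(4-hydroxy-3,5-dimethoxyphenyl)-2-[4-(3-hydroxypropyl)-2-methoxyphenoxy]propan-1-ol (racemate, 1S,2R drawn) | COc1cc(CCCO)ccc1O[C@H](C)[C@@H](O)c1cc(OC)c(O)c(OC)c1 | intermediate
5 | erythro-2-[4-(3-hydroxypropyl)-2-methoxyphenoxy]-1-(3,4,5-trimethoxyphenyl)propan-1-ol (racemate, 1S,2R drawn) | COc1cc(CCCO)ccc1O[C@H](C)[C@@H](O)c1cc(OC)c(OC)c(OC)c1 | intermediate
6 | (1S,2R)-2-[4-(3-hydroxypropyl)-2-methoxyphenoxy]-1-(3,4,5-trimethoxyphenyl)propan-1-ol | COc1cc(CCCO)ccc1O[C@H](C)[C@@H](O)c1cc(OC)c(OC)c(OC)c1 | target

## Step count and risks

Total step count: 3. Longest linear sequence: 3 steps; both starting phenols are commercial, so there is no separate branch.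

**Step 1 (key step).** Self-coupling of the more easily oxidised 1 (through O4–C8 and C8–C8) and bonding of C8 to the free C5' of ring B may take most of the material, and the phenolic product may be oxidised further. The cause is that Ag2O distinguishes the phenols only by their oxidation potentials, and nothing in 2 blocks C5'.

Fallback: an ionic construction of the same C8–O4' bond, setting out from 2 and returning at 5. The commercial ketone 1-(3,4,5-trimethoxyphenyl)propan-1-one F1 is brominated at its α-carbon with CuBr2 in EtOAc–CHCl3 at reflux to give racemic 2-bromo-1-(3,4,5-trimethoxyphenyl)propan-1-one F2. The phenoxide of 2 (K2CO3, acetone, reflux) displaces the bromide in an SN2 reaction; the side-chain alcohol is not deprotonated and stays out. This gives racemic 2-[4-(3-hydroxypropyl)-2-methoxyphenoxy]-1-(3,4,5-trimethoxyphenyl)propan-1-one F3. Reduction with Zn(BH4)2 in Et2O at 0 °C should then favour the erythro alcohol: zinc bridges the carbonyl and aryl ether oxygens and hydride arrives past the C8 hydrogen. After chromatographic removal of the residual threo diastereomer the sequence re-enters at racemate 5, and the methylation of step 2 is no longer needed.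

**Step 2.** The two diastereomeric racemates may co-elute on silica, since they differ only in the relative configuration of two adjacent acyclic centres. A large part of the coupled material is also lost as the threo series.

Fallback: a stereoconvergent detour that sets out from 5, taken as its unseparated mixture with the threo diastereomer, and returns at 5. Both hydroxyls are oxidised with Dess–Martin periodinane (NaHCO3, CH2Cl2, rt), which erases C7 and gives the racemic keto aldehyde 3-(3-methoxy-4-{[1-oxo-1-(3,4,5-trimethoxyphenyl)propan-2-yl]oxy}phenyl)propanal F4. Zn(BH4)2 in Et2O at 0 °C then returns the aldehyde to the primary alcohol and reduces the ketone under the same chelation control as above. Both diastereomers are thereby funnelled into erythro-enriched 5, which a short column or a crystallisation should finish.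

**Step 3.** Resolution of the two enantiomers may be insufficient at preparative loading, because separation on a chiral phase cannot be predicted from structure and may allow only small injections.

Fallback: covalent diastereomers, setting out from 5 and returning at 6. Both hydroxyls of 5 are acylated with (1S,4R)-camphanic chloride (pyridine, cat. DMAP, CH2Cl2). This gives the bis[(1S,4R)-camphanate] of 6, F5, together with the bis[(1S,4R)-camphanate] of the (1R,2S)-enantiomer, F6. The two are diastereomers and can be parted by crystallisation or ordinary chromatography. F5, identified by crystal structure analysis or by cleaving a sample, is hydrolysed with LiOH in THF–H2O to give 6.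

Further compounds
F1 | step 1 | 1-(3,4,5-trimethoxyphenyl)propan-1-one | CCC(=O)c1cc(OC)c(OC)c(OC)c1
F2 | step 1 | 2-bromo-1-(3,4,5-trimethoxyphenyl)propan-1-one (racemate, S drawn) | C[C@H](Br)C(=O)c1cc(OC)c(OC)c(OC)c1
F3 | step 1 | 2-[4-(3-hydroxypropyl)-2-methoxyphenoxy]-1-(3,4,5-trimethoxyphenyl)propan-1-one (racemate, R drawn) | COc1cc(CCCO)ccc1O[C@H](C)C(=O)c1cc(OC)c(OC)c(OC)c1
F4 | step 2 | 3-(3-methoxy-4-{[1-oxo-1-(3,4,5-trimethoxyphenyl)propan-2-yl]oxy}phenyl)propanal (racemate, R drawn) | COc1cc(CCC=O)ccc1O[C@H](C)C(=O)c1cc(OC)c(OC)c(OC)c1
F5 | step 3 | bis[(1S,4R)-camphanate] of 6 (both hydroxyls acylated) | COc1cc(CCCOC(=O)[C@@]23CC[C@@](C)(C(=O)O2)C3(C)C)ccc1O[C@H](C)[C@@H](OC(=O)[C@@]23CC[C@@](C)(C(=O)O2)C3(C)C)c1cc(OC)c(OC)c(OC)c1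
F6 | step 3 | bis[(1S,4R)-camphanate] of the (1R,2S)-enantiomer of 6 | COc1cc(CCCOC(=O)[C@@]23CC[C@@](C)(C(=O)O2)C3(C)C)ccc1O[C@@H](C)[C@H](OC(=O)[C@@]23CC[C@@](C)(C(=O)O2)C3(C)C)c1cc(OC)c(OC)c(OC)c1
A1 | alternative 1 | 3-methoxy-4-{[(1S,2R)-1-(methoxymethoxy)-1-(3,4,5-trimethoxyphenyl)propan-2-yl]oxy}benzaldehyde | COc1cc(C=O)ccc1O[C@H](C)[C@@H](OCOC)c1cc(OC)c(OC)c(OC)c1
A2 | alternative 1 | 4-fluoro-3-methoxybenzaldehyde | COc1cc(C=O)ccc1F
A3 | alternative 1 | (1S,2R)-1-(methoxymethoxy)-1-(3,4,5-trimethoxyphenyl)propan-2-ol | O[C@H](C)[C@@H](OCOC)c1cc(OC)c(OC)c(OC)c1
A4 | alternative 2 | (R)-2-hydroxy-1-(3,4,5-trimethoxyphenyl)propan-1-one | O[C@H](C)C(=O)c1cc(OC)c(OC)c(OC)c1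
A5 | alternative 2 | 3,4,5-trimethoxybenzaldehyde | COc1cc(C=O)cc(OC)c1OC
A6 | alternative 2 | acetaldehyde | CC=O
A7 | alternative 3 | (1S,2R)-2-{4-[3-(tert-butyldimethylsilyloxy)propyl]-2-methoxyphenoxy}-1-(3,4,5-trimethoxyphenyl)propan-1-ol | COc1cc(CCCO[Si](C)(C)C(C)(C)C)ccc1O[C@H](C)[C@@H](O)c1cc(OC)c(OC)c(OC)c1
A8 | alternative 3 | (R)-2-{4-[3-(tert-butyldimethylsilyloxy)propyl]-2-methoxyphenoxy}propanal | COc1cc(CCCO[Si](C)(C)C(C)(C)C)ccc1O[C@H](C)C=O
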